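## Retrosynthetic overview

1. Target 27 ⇐ aldehyde 20 + C15 ylide 25 (Wittig, then diimide). The carbon of the C2 hydroxymethyl group becomes C1′ of the side chain; 25 comes from (2E,6E)-farnesol.
2. 20 ⇐ keto diol 19 ⇐ bridged ketal 16. An acetyl-anion equivalent adds to the one free carbonyl (C9), then acid frees the C6 ketone and the CH2OH group.
3. 16 ⇐ 14 (key). The spiro carbon C5 lies between C6 and C9 of the cyclopentene ring, both at carbonyl level, and is stereogenic only once they differ. C2 (CH3/CH2OH) is 1,3 to C5 across O1 of the tetrahydrofuran, so its CH2OH reaches C6 alone and ties it up in a temporary 1,4-dioxane ring (a 3,8-dioxabicyclo[3.2.1]octane mixed methyl ketal).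
4. 14 ⇐ 12 (oxidative C5–O1 spiro-etherification) ⇐ dione 8 + aldehyde 4 (reductive alkylation); 8 from 2,3-dimethylmaleic anhydride, 4 from (R)-citramalic acid.
5. Ring order: cyclopentenedione, then tetrahydrofuran (spiro), then the temporary dioxane bridge, which is opened again in step 14.

Key step: step 12

Remark: the target is taken exactly as drawn, (2S,5R,9S) in the core with a (4R,8R) chain; its C2 centre maps onto (R)-citramalic acid, and the descriptor changes from R to S only in the last step because the CIP priorities change. Atom numbers in the text follow the 1-oxaspiro[4.4]nonane core (O1, C2, C3, C4, spiro C5, C6–C9); compounds 15–18 are named as tricycles.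

## Route

Step 1
Reactants: 1 (R)-citramalic acid
Product: 2 (R)-2-methylbutane-1,2,4-triol
Conditions: BH3·SMe2, B(OMe)3, THF, 0 °C to rt; MeOH
Reagents that add atoms: none
Why: Borane reduction of both carboxyl groups of a hydroxy diacid is a standard way to the triol and leaves the tertiary carbinol centre untouched, so the configuration is kept.

Step 2
Reactants: 2 (R)-2-methylbutane-1,2,4-triol
Product: 3 2-[(4R)-2,2,4-trimethyl-1,3-dioxolan-4-yl]ethan-1-ol
Conditions: 2,2-dimethoxypropane, TsOH (cat.), acetone, rt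
Reagents that add atoms: 2,2-dimethoxypropane, COC(C)(C)OC
Why: Acetonide formation under thermodynamic control prefers the five-membered dioxolane across the 1,2-diol over the six-membered ring through the tertiary and the 4-hydroxyl, which leaves the primary 4-hydroxyl free.

Step 3
Reactants: 3 2-[(4R)-2,2,4-trimethyl-1,3-dioxolan-4-yl]ethan-1-ol
Product: 4 2-[(4R)-2,2,4-trimethyl-1,3-dioxolan-4-yl]acetaldehyde
Conditions: (COCl)2, DMSO, CH2Cl2, −78 °C; Et3N, −78 to 0 °C
Reagents that add atoms: none
Why: Swern oxidation stops at the aldehyde, and the cold, brief exposure to base avoids β-elimination of the acetonide oxygen.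

Step 4
Reactants: 5 2,3-dimethylmaleic anhydride
Product: 6 methyl (2E)-2-(3,4-dimethyl-5-oxofuran-2(5H)-ylidene)acetate
Conditions: Ph3P=CHCO2Me, toluene, reflux
Reagents that add atoms: methyl (triphenylphosphoranylidene)acetate, COC(=O)C=P(c1ccccc1)(c1ccccc1)c1ccccc1
Why: Wittig olefination of one anhydride carbonyl by a stabilised ylide gives the enol lactone (ylidenebutenolide), and either alkene geometry serves in the next step.

Step 5
Reactants: 6 methyl (2E)-2-(3,4-dimethyl-5-oxofuran-2(5H)-ylidene)acetate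
Product: 7 methyl 3,4-dimethyl-2,5-dioxocyclopent-3-ene-1-carboxylate
Conditions: NaOMe, MeOH, reflux; aq. HCl
Reagents that add atoms: none
Why: Methoxide opens the enol lactone to a keto diester enolate that recloses on carbon by Dieckmann-type acylation, the known rearrangement of ylidenebutenolides and alkylidenephthalides to cyclic 1,3-diones.

Step 6
Reactants: 7 methyl 3,4-dimethyl-2,5-dioxocyclopent-3-ene-1-carboxylate
Product: 8 4,5-dimethylcyclopent-4-ene-1,3-dione
Conditions: 2 M aq. HCl, AcOH, 90 °C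
Reagents that add atoms: none
Why: Acid hydrolysis of the β,β′-diketo ester and loss of CO2 from the resulting acid is the standard decarboxylation used for indane-1,3-dione and its relatives.

Step 7
Reactants: 4 2-[(4R)-2,2,4-trimethyl-1,3-dioxolan-4-yl]acetaldehyde; 8 4,5-dimethylcyclopent-4-ene-1,3-dione
Product: 10 4,5-dimethyl-2-{2-[(4R)-2,2,4-trimethyl-1,3-dioxolan-4-yl]ethyl}cyclopent-4-ene-1,3-dione, via Knoevenagel alkylidene dione 9 (not isolated)
Conditions: Hantzsch ester, L-proline (cat.), CH2Cl2, rt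
Reagents that add atoms: none
Why: Amine-catalysed Knoevenagel condensation at the acidic C2 of the dione, then conjugate hydride transfer from the Hantzsch ester to the exocyclic alkylidene (three-component reductive alkylation), gives C-monoalkylation without O-alkylation, and the tetrasubstituted ring alkene is too hindered to be reduced.

Step 8
Reactants: 10 4,5-dimethyl-2-{2-[(4R)-2,2,4-trimethyl-1,3-dioxolan-4-yl]ethyl}cyclopent-4-ene-1,3-dione
Product: 11 2-[(3R)-3,4-dihydroxy-3-methylbutyl]-4,5-dimethylcyclopent-4-ene-1,3-dione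
Conditions: 80% aq. AcOH, 40 °C
Reagents that add atoms: none
Why: Mild acid hydrolysis of the acetonide; the ene-dione cannot be trapped as a cyclic enol ether by the freed hydroxyls because that would create a cyclopentadienone.

Step 9
Reactants: 11 2-[(3R)-3,4-dihydroxy-3-methylbutyl]-4,5-dimethylcyclopent-4-ene-1,3-dione
Product: 12 2-[(3R)-4-{[tert-butyl(dimethyl)silyl]oxy}-3-hydroxy-3-methylbutyl]-4,5-dimethylcyclopent-4-ene-1,3-dione
Conditions: TBSCl, imidazole, CH2Cl2, 0 °C
Reagents that add atoms: tert-butyldimethylsilyl chloride, CC(C)(C)[Si](C)(C)Cl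
Why: Silylation is selective for the primary over the tertiary hydroxyl, so that only the tertiary oxygen is left to close the ring in the next step.

Step 10
Reactants: 12 2-[(3R)-4-{[tert-butyl(dimethyl)silyl]oxy}-3-hydroxy-3-methylbutyl]-4,5-dimethylcyclopent-4-ene-1,3-dione
Product: 13 (2R)-2-({[tert-butyl(dimethyl)silyl]oxy}methyl)-2,7,8-trimethyl-1-oxaspiro[4.4]non-7-ene-6,9-dione
Conditions: PhI(OAc)2, K2CO3, MeCN, 0 °C to rt
Reagents that add atoms: none
Why: Iodine(III)-mediated oxidative cycloetherification (intramolecular α-oxygenation of a 2-substituted 1,3-dione): the enolate is converted into an iodane at the central carbon and the tertiary hydroxyl displaces iodobenzene in a 5-exo closure that forms the C5–O1 bond, while C5 is not yet stereogenic and the C2 centre is not touched.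

Step 11
Reactants: 13 (2R)-2-({[tert-butyl(dimethyl)silyl]oxy}methyl)-2,7,8-trimethyl-1-oxaspiro[4.4]non-7-ene-6,9-dione
Product: 14 (2R)-2-(hydroxymethyl)-2,7,8-trimethyl-1-oxaspiro[4.4]non-7-ene-6,9-dione
Conditions: HF·pyridine, THF, 0 °C to rt
Reagents that add atoms: none
Why: Fluoride cleavage of the primary silyl ether under acidic buffering; a basic fluoride source is avoided because a free alkoxide could add to C6 and open the non-enolisable 1,3-dione by retro-Claisen cleavage.

Step 12
Reactants: 14 (2R)-2-(hydroxymethyl)-2,7,8-trimethyl-1-oxaspiro[4.4]non-7-ene-6,9-dione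
Product: 16 (1R,5S,8R)-5-methoxy-3,4,8-trimethyl-6,11-dioxatricyclo[6.2.1.0^1,5]undec-3-en-2-one (bridged methyl ketal), via bridged hemiketal 15 (not isolated)
Conditions: CSA (cat.), HC(OMe)3, MeOH, rt; Et3N quench
Reagents that add atoms: methanol, CO; trimethyl orthoformate, COC(OC)OC (methoxy donor by exchange and water scavenger)
Why: The primary hydroxyl adds under acid catalysis to the only carbonyl it can reach, C6 on its own face of the tetrahydrofuran, to give hemiketal 15, which ionises to the bicyclic oxocarbenium ion and is captured by methanol while the orthoformate removes the water. The closest known reaction type is the conversion of a δ-hydroxy ketone into its cyclic methyl ketal (methyl lactol ether), used here as an internal protection that also desymmetrises the dione. The one ring closed is the 1,4-dioxane O–CH2–C2–O1–C5–C6, formed by 6-exo-trig attack of oxygen on the carbonyl, which gives a 3,8-dioxabicyclo[3.2.1]octane fused to the cyclopentenone. The spiro carbon C5 becomes stereogenic (R) because the C2 centre from citramalic acid decides which of the two otherwise equivalent carbonyls is bridged, and the ketal carbon has no choice, since the new ring oxygen must lie on the O1 face of the carbocycle (cis ring fusion), which leaves the methoxy group on the C4 face. The step needs site selectivity between C6 and C9, secured by the tether geometry (C9 lies on the methyl face, out of reach), and restraint from dimethyl ketal formation at C9, secured by the hindrance of that carbonyl between the quaternary C5 and the tetrasubstituted alkene and by the reversibility of an acyclic ketal, which a brief mild aqueous acid wash should take off again.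

Step 13
Reactants: 16 (1R,5S,8R)-5-methoxy-3,4,8-trimethyl-6,11-dioxatricyclo[6.2.1.0^1,5]undec-3-en-2-one
Product: 17 (1R,2R,5S,8R)-2-(1-ethoxyethenyl)-5-methoxy-3,4,8-trimethyl-6,11-dioxatricyclo[6.2.1.0^1,5]undec-3-en-2-ol
Conditions: CH2=CHOEt, t-BuLi, THF, −78 to 0 °C; CeCl3, −78 °C; then 16, −78 °C; aq. NaHCO3
Reagents that add atoms: ethyl vinyl ether, C=COCC
Why: Organocerium 1,2-addition of an acyl-anion equivalent to the only free carbonyl: the reagent should enter on the face syn to the ring oxygen (O1 of the core, O11 here), which can bind cerium and is smaller than the methylene group and the methoxy group that flank the other face, so that the new carbinol carries OH anti to that oxygen; the low basicity of the cerium reagent avoids deprotonation of the enone methyl groups.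

Step 14
Reactants: 17 (1R,2R,5S,8R)-2-(1-ethoxyethenyl)-5-methoxy-3,4,8-trimethyl-6,11-dioxatricyclo[6.2.1.0^1,5]undec-3-en-2-ol
Product: 19 (2R,5R,9S)-9-acetyl-9-hydroxy-2-(hydroxymethyl)-2,7,8-trimethyl-1-oxaspiro[4.4]non-7-en-6-one, via acetyl ketal 18 (not isolated)
Conditions: 1 M aq. HCl, THF, rt
Reagents that add atoms: water, O
Why: Dilute acid first hydrolyses the enol ether to the methyl ketone and then opens the mixed ketal through its oxocarbenium ion to release the conjugated C6 ketone and the primary alcohol; the tertiary carbinol is safe because a cation at C9 would sit next to the acetyl group, and no stereocentre is epimerisable.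

Step 15
Reactants: 19 (2R,5R,9S)-9-acetyl-9-hydroxy-2-(hydroxymethyl)-2,7,8-trimethyl-1-oxaspiro[4.4]non-7-en-6-one
Product: 20 (2R,5R,9S)-9-acetyl-9-hydroxy-2,7,8-trimethyl-6-oxo-1-oxaspiro[4.4]non-7-ene-2-carbaldehyde
Conditions: Dess–Martin periodinane, CH2Cl2, 0 °C to rt
Reagents that add atoms: none
Why: Dess–Martin oxidation of the primary alcohol; the tertiary alcohol cannot be oxidised and the aldehyde has no α-hydrogen, so nothing can epimerise.

Step 16
Reactants: 21 (2E,6E)-farnesol
Product: 22 (3R,7R)-3,7,11-trimethyldodecan-1-ol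
Conditions: H2 (50 bar), chiral [Ir(cod)(N,P-ligand)]BArF (cat.), CH2Cl2, rt
Reagents that add atoms: none
Why: Iridium-catalysed asymmetric hydrogenation of trisubstituted alkenes: the two E-alkenes C2=C3 and C6=C7 present the same enantioface pattern to the catalyst, so C3 and C7 are set in the same sense (R,R with the proper catalyst enantiomer), and C11 is not stereogenic.

Step 17
Reactants: 22 (3R,7R)-3,7,11-trimethyldodecan-1-ol
Product: 23 (3R,7R)-1-bromo-3,7,11-trimethyldodecane
Conditions: CBr4, PPh3, CH2Cl2, 0 °C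
Reagents that add atoms: tetrabromomethane, BrC(Br)(Br)Br
Why: Appel bromination of a primary alcohol, which does not touch the remote stereocentres.

Step 18
Reactants: 23 (3R,7R)-1-bromo-3,7,11-trimethyldodecane
Product: 24 [(3R,7R)-3,7,11-trimethyldodecyl]triphenylphosphonium bromide
Conditions: PPh3, MeCN, reflux
Reagents that add atoms: triphenylphosphine, c1ccccc1P(c1ccccc1)c1ccccc1
Why: SN2 quaternisation of triphenylphosphine by a primary bromide.

Step 19
Reactants: 20 (2R,5R,9S)-9-acetyl-9-hydroxy-2,7,8-trimethyl-6-oxo-1-oxaspiro[4.4]non-7-ene-2-carbaldehyde; 24 [(3R,7R)-3,7,11-trimethyldodecyl]triphenylphosphonium bromide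
Product: 26 (2R,5R,9S)-9-acetyl-9-hydroxy-2,7,8-trimethyl-2-[(1Z,4R,8R)-4,8,12-trimethyltridec-1-en-1-yl]-1-oxaspiro[4.4]non-7-en-6-one, via phosphorus ylide 25 (not isolated)
Conditions: 24, NaHMDS, THF, 0 °C; then 20, −78 to 0 °C
Reagents that add atoms: none
Why: Wittig olefination: the non-stabilised ylide reacts with the aldehyde at −78 °C much faster than with the hindered enone or the methyl ketone on a quaternary carbon and is too weak a base to deprotonate the tertiary alcohol appreciably; the alkene geometry (Z expected) does not matter because the alkene is reduced next.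

Step 20
Reactants: 26 (2R,5R,9S)-9-acetyl-9-hydroxy-2,7,8-trimethyl-2-[(1Z,4R,8R)-4,8,12-trimethyltridec-1-en-1-yl]-1-oxaspiro[4.4]non-7-en-6-one
Product: 27 alpha-tocospiro A, (2S,5R,9S)-9-acetyl-9-hydroxy-2,7,8-trimethyl-2-[(4R,8R)-4,8,12-trimethyltridecyl]-1-oxaspiro[4.4]non-7-en-6-one
Conditions: 2-nitrobenzenesulfonylhydrazide, Et3N, CH2Cl2, rt
Reagents that add atoms: none
Why: Diimide reduction transfers H2 to the unpolarised 1,2-disubstituted alkene and leaves the tetrasubstituted, electron-poor enone alkene and both ketones alone; no stereocentre is affected.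

## Compound list

1 | (R)-citramalic acid | OC(=O)C[C@](C)(C(=O)O)O | starting material
2 | (R)-2-methylbutane-1,2,4-triol | OCC[C@](C)(CO)O | intermediate
3 | 2-[(4R)-2,2,4-trimethyl-1,3-dioxolan-4-yl]ethan-1-ol | OCC[C@]1(C)COC(C)(C)O1 | intermediate
4 | 2-[(4R)-2,2,4-trimethyl-1,3-dioxolan-4-yl]acetaldehyde | O=CC[C@]1(C)COC(C)(C)O1 | intermediate
5 | 2,3-dimethylmaleic anhydride | CC1=C(C)C(=O)OC1=O | starting material
6 | methyl (2E)-2-(3,4-dimethyl-5-oxofuran-2(5H)-ylidene)acetate | COC(=O)/C=C1/OC(=O)C(C)=C1C | intermediate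
7 | methyl 3,4-dimethyl-2,5-dioxocyclopent-3-ene-1-carboxylate | COC(=O)C1C(=O)C(C)=C(C)C1=O | intermediate
8 | 4,5-dimethylcyclopent-4-ene-1,3-dione | CC1=C(C)C(=O)CC1=O | intermediate
9 | 4,5-dimethyl-2-{2-[(4R)-2,2,4-trimethyl-1,3-dioxolan-4-yl]ethylidene}cyclopent-4-ene-1,3-dione | CC1=C(C)C(=O)C(=CC[C@]2(C)COC(C)(C)O2)C1=O | intermediate
10 | 4,5-dimethyl-2-{2-[(4R)-2,2,4-trimethyl-1,3-dioxolan-4-yl]ethyl}cyclopent-4-ene-1,3-dione | CC1=C(C)C(=O)C(CC[C@]2(C)COC(C)(C)O2)C1=O | intermediate
11 | 2-[(3R)-3,4-dihydroxy-3-methylbutyl]-4,5-dimethylcyclopent-4-ene-1,3-dione | CC1=C(C)C(=O)C(CC[C@](C)(CO)O)C1=O | intermediate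
12 | 2-[(3R)-4-{[tert-butyl(dimethyl)silyl]oxy}-3-hydroxy-3-methylbutyl]-4,5-dimethylcyclopent-4-ene-1,3-dione | CC1=C(C)C(=O)C(CC[C@](C)(CO[Si](C)(C)C(C)(C)C)O)C1=O | intermediate
13 | (2R)-2-({[tert-butyl(dimethyl)silyl]oxy}methyl)-2,7,8-trimethyl-1-oxaspiro[4.4]non-7-ene-6,9-dione | CC1=C(C)C(=O)C2(CC[C@](C)(CO[Si](C)(C)C(C)(C)C)O2)C1=O | intermediate
14 | (2R)-2-(hydroxymethyl)-2,7,8-trimethyl-1-oxaspiro[4.4]non-7-ene-6,9-dione | CC1=C(C)C(=O)C2(CC[C@](C)(CO)O2)C1=O | intermediate
15 | (1R,5S,8R)-5-hydroxy-3,4,8-trimethyl-6,11-dioxatricyclo[6.2.1.0^1,5]undec-3-en-2-one (bridged hemiketal) | O=C1C(C)=C(C)[C@]2(O)OC[C@@]3(C)CC[C@@]12O3 | intermediate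
16 | (1R,5S,8R)-5-methoxy-3,4,8-trimethyl-6,11-dioxatricyclo[6.2.1.0^1,5]undec-3-en-2-one (bridged methyl ketal) | O=C1C(C)=C(C)[C@]2(OC)OC[C@@]3(C)CC[C@@]12O3 | intermediate
17 | (1R,2R,5S,8R)-2-(1-ethoxyethenyl)-5-methoxy-3,4,8-trimethyl-6,11-dioxatricyclo[6.2.1.0^1,5]undec-3-en-2-ol | CCOC(=C)[C@]1(O)C(C)=C(C)[C@]2(OC)OC[C@@]3(C)CC[C@@]12O3 | intermediate
18 | 1-[(1R,2S,5S,8R)-2-hydroxy-5-methoxy-3,4,8-trimethyl-6,11-dioxatricyclo[6.2.1.0^1,5]undec-3-en-2-yl]ethan-1-one | CC(=O)[C@]1(O)C(C)=C(C)[C@]2(OC)OC[C@@]3(C)CC[C@@]12O3 | intermediate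
19 | (2R,5R,9S)-9-acetyl-9-hydroxy-2-(hydroxymethyl)-2,7,8-trimethyl-1-oxaspiro[4.4]non-7-en-6-one | CC(=O)[C@]1(O)C(C)=C(C)C(=O)[C@@]12CC[C@](C)(CO)O2 | intermediate
20 | (2R,5R,9S)-9-acetyl-9-hydroxy-2,7,8-trimethyl-6-oxo-1-oxaspiro[4.4]non-7-ene-2-carbaldehyde | CC(=O)[C@]1(O)C(C)=C(C)C(=O)[C@@]12CC[C@](C)(C=O)O2 | intermediate
21 | (2E,6E)-farnesol | CC(C)=CCC/C(C)=C/CC/C(C)=C/CO | starting material
22 | (3R,7R)-3,7,11-trimethyldodecan-1-ol | OCC[C@H](C)CCC[C@H](C)CCCC(C)C | intermediate
23 | (3R,7R)-1-bromo-3,7,11-trimethyldodecane | BrCC[C@H](C)CCC[C@H](C)CCCC(C)C | intermediate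
24 | [(3R,7R)-3,7,11-trimethyldodecyl]triphenylphosphonium bromide | [Br-].c1ccccc1[P+](CC[C@H](C)CCC[C@H](C)CCCC(C)C)(c1ccccc1)c1ccccc1 | intermediate
25 | [(3R,7R)-3,7,11-trimethyldodecylidene]triphenylphosphorane | c1ccccc1P(=CC[C@H](C)CCC[C@H](C)CCCC(C)C)(c1ccccc1)c1ccccc1 | intermediate
26 | (2R,5R,9S)-9-acetyl-9-hydroxy-2,7,8-trimethyl-2-[(1Z,4R,8R)-4,8,12-trimethyltridec-1-en-1-yl]-1-oxaspiro[4.4]non-7-en-6-one | CC(=O)[C@]1(O)C(C)=C(C)C(=O)[C@@]12CC[C@](C)(/C=C\C[C@H](C)CCC[C@H](C)CCCC(C)C)O2 | intermediate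
27 | alpha-tocospiro A, (2S,5R,9S)-9-acetyl-9-hydroxy-2,7,8-trimethyl-2-[(4R,8R)-4,8,12-trimethyltridecyl]-1-oxaspiro[4.4]non-7-en-6-one | CC(=O)[C@]1(O)C(C)=C(C)C(=O)[C@@]12CC[C@](C)(CCC[C@H](C)CCC[C@H](C)CCCC(C)C)O2 | target

## Step count

Total steps: 20. Longest linear sequence: 14 steps (from 1 through steps 1–3, 7–15, 19 and 20; the branch from 5 through steps 4–6 is equally long).

## Steps most likely to fail

1. Step 12 (key step). The ring-closing equilibrium may be unfavourable, because the cis-fused cyclopentenone forces the new dioxane ring towards a boat, and methanol may then ketalise C6 and C9 without site selection. The fallback replaces covalent bridging by steric shielding, sets out from 14 and comes back at 19. The primary alcohol of 14 is silylated (TBDPSCl, imidazole) to (2R)-2-({[tert-butyl(diphenyl)silyl]oxy}methyl)-2,7,8-trimethyl-1-oxaspiro[4.4]non-7-ene-6,9-dione F1. The large silyloxymethyl group sits beside O1 on the C6 side, so one equivalent of the cerium reagent of step 13 at −78 °C, entering syn to O1, should be turned towards C9 and give (2R,5R,9R)-2-({[tert-butyl(diphenyl)silyl]oxy}methyl)-9-(1-ethoxyethenyl)-9-hydroxy-2,7,8-trimethyl-1-oxaspiro[4.4]non-7-en-6-one F2. Dilute aqueous HCl converts it into (2R,5R,9S)-9-acetyl-2-({[tert-butyl(diphenyl)silyl]oxy}methyl)-9-hydroxy-2,7,8-trimethyl-1-oxaspiro[4.4]non-7-en-6-one F3, from which the regioisomer formed by attack at C6 would have to be separated by chromatography. HF·pyridine then gives 19.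

2. Step 10. Transfer of acetate from iodine(III) to C5, or simple loss of the iodane, may outrun attack by the hindered tertiary hydroxyl on a carbon that becomes quaternary. The fallback makes the C5–O1 bond first by carbenoid O–H insertion and closes the ring by C-alkylation; it sets out from 8 and 3 and comes back at 13.
   - Diazo transfer (4-acetamidobenzenesulfonyl azide, Et3N, MeCN) converts 8 into 2-diazo-4,5-dimethylcyclopent-4-ene-1,3-dione F4.
   - Appel bromination of 3 (CBr4, PPh3) gives (4R)-4-(2-bromoethyl)-2,2,4-trimethyl-1,3-dioxolane F5.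
   - Aqueous acetic acid gives (2R)-4-bromo-2-methylbutane-1,2-diol F6.
   - TBSCl and imidazole give the primary silyl ether (2R)-4-bromo-1-{[tert-butyl(dimethyl)silyl]oxy}-2-methylbutan-2-ol F7.
   - Rh2(OAc)4-catalysed O–H insertion of the carbenoid from F4 into the tertiary alcohol gives 2-{[(2R)-4-bromo-1-{[tert-butyl(dimethyl)silyl]oxy}-2-methylbutan-2-yl]oxy}-4,5-dimethylcyclopent-4-ene-1,3-dione F8.
   - K2CO3 in DMF closes the tetrahydrofuran by 5-exo-tet C-alkylation of the dione enolate (O-alkylation would need a seven-membered ring) and gives 13.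

3. Step 13. Facial selectivity may be poor, or the carbon nucleophile may enter anti to the ring oxygen if the polar effect of the C–O bond outweighs chelation and size. The fallback brings in the carbon without a stereochemical demand and delivers the oxygen to the face anti to the ring oxygen instead; it sets out from 16 and comes back at 18. Wittig olefination of 16 with ethylidenetriphenylphosphorane (EtPPh3Br, KOtBu, THF, reflux) gives (1R,5S,8R)-2-ethylidene-5-methoxy-3,4,8-trimethyl-6,11-dioxatricyclo[6.2.1.0^1,5]undec-3-ene F9, of either alkene geometry. Catalytic OsO4 with NMO should dihydroxylate the exocyclic trisubstituted alkene, not the tetrasubstituted ring alkene, from the face anti to the allylic ring oxygen, the usual preference of osmylation, and give (1R,2R,5S,8R)-2-(1-hydroxyethyl)-5-methoxy-3,4,8-trimethyl-6,11-dioxatricyclo[6.2.1.0^1,5]undec-3-en-2-ol F10. Dess–Martin oxidation of the secondary alcohol gives 18, which the conditions of step 14 hydrolyse to 19.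

## Further compounds

F1 | step 12 | (2R)-2-({[tert-butyl(diphenyl)silyl]oxy}methyl)-2,7,8-trimethyl-1-oxaspiro[4.4]non-7-ene-6,9-dione | CC1=C(C)C(=O)C2(CC[C@](C)(CO[Si](c3ccccc3)(c3ccccc3)C(C)(C)C)O2)C1=O
F2 | step 12 | (2R,5R,9R)-2-({[tert-butyl(diphenyl)silyl]oxy}methyl)-9-(1-ethoxyethenyl)-9-hydroxy-2,7,8-trimethyl-1-oxaspiro[4.4]non-7-en-6-one | CCOC(=C)[C@]1(O)C(C)=C(C)C(=O)[C@@]12CC[C@](C)(CO[Si](c3ccccc3)(c3ccccc3)C(C)(C)C)O2
F3 | step 12 | (2R,5R,9S)-9-acetyl-2-({[tert-butyl(diphenyl)silyl]oxy}methyl)-9-hydroxy-2,7,8-trimethyl-1-oxaspiro[4.4]non-7-en-6-one | CC(=O)[C@]1(O)C(C)=C(C)C(=O)[C@@]12CC[C@](C)(CO[Si](c3ccccc3)(c3ccccc3)C(C)(C)C)O2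
F4 | step 10 | 2-diazo-4,5-dimethylcyclopent-4-ene-1,3-dione | CC1=C(C)C(=O)C(=[N+]=[N-])C1=O
F5 | step 10 | (4R)-4-(2-bromoethyl)-2,2,4-trimethyl-1,3-dioxolane | BrCC[C@]1(C)COC(C)(C)O1
F6 | step 10 | (2R)-4-bromo-2-methylbutane-1,2-diol | BrCC[C@](C)(CO)O
F7 | step 10 | (2R)-4-bromo-1-{[tert-butyl(dimethyl)silyl]oxy}-2-methylbutan-2-ol | BrCC[C@](C)(CO[Si](C)(C)C(C)(C)C)O
F8 | step 10 | 2-{[(2R)-4-bromo-1-{[tert-butyl(dimethyl)silyl]oxy}-2-methylbutan-2-yl]oxy}-4,5-dimethylcyclopent-4-ene-1,3-dione | CC1=C(C)C(=O)C(O[C@](C)(CCBr)CO[Si](C)(C)C(C)(C)C)C1=O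
F9 | step 13 | (1R,5S,8R)-2-ethylidene-5-methoxy-3,4,8-trimethyl-6,11-dioxatricyclo[6.2.1.0^1,5]undec-3-ene (alkene geometry left open) | CC=C1C(C)=C(C)[C@]2(OC)OC[C@@]3(C)CC[C@@]12O3
F10 | step 13 | (1R,2R,5S,8R)-2-(1-hydroxyethyl)-5-methoxy-3,4,8-trimethyl-6,11-dioxatricyclo[6.2.1.0^1,5]undec-3-en-2-ol (secondary carbinol configuration left open) | CC(O)[C@]1(O)C(C)=C(C)[C@]2(OC)OC[C@@]3(C)CC[C@@]12O3
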